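**Plan**

Locants (target): C1 carries benzoyl; C3 is the quaternary carbon shared with the cyclopentane; C5 carries geranyl; C2, C4, C9 are the ketones between C1/C3, C3/C5, C5/C1; C6 (CH2), C7 (CH), C8 (CMe2) bridge C5 to C1; C10 is the CH2 from C7 to the cyclopentane CH C11; C12 is the ring CMe2; C13, C14 its CH2 groups (C14 on C3).
Cuts: first C5–C6 (cage opened to a C7=C6 methylene, reached from an allylsilane), then C1–C8, the bond between two fully substituted carbons inside the seven-membered ring C1–C8–C7–C10–C11–C3–C2. Because C2 is a carbonyl carbon next to C1 and C10 is tied to it through C3–C11, this ring is the [3,3] product of the allyl vinyl ether C1=C2–O–C10–C7=C8, a dihydrofuran enol ether.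
Further cuts: O–C2 (cyclodehydration), C1–C2 and C4–C5 (two Claisen-type acylations joining a lactone acid to a benzoyl/geranyl β-diketone), C10–C7 (alkenyl addition to an aldehyde), C3–C14 and C3–C11 (cyclopentane from bromomalonate and a bromo aldehyde).
Forward order of rings: cyclopentane, γ-lactone, trione ring, dihydrofuran, seven-membered ring (the dihydrofuran is consumed), cage.
Stereochemistry: C11 by catalyst control (enamine/photoredox α-alkylation); C10 by chelation-controlled addition; C3 by lactonisation on the cis ester; C1 by the suprafacial shift on the C10-bearing face; C5 and C7 by the cage geometry.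

Key step: step 12

Assumption: β-di- and tricarbonyl compounds are drawn as keto forms although they will be largely enolised; C5 (and C1 in 19 and 20) is configurationally labile and is left undefined until the cage fixes it.

**Route**

Step 1
Reactants: 1 methyl 3,3-dimethylpent-4-enoate
Product: 2 methyl 5-bromo-3,3-dimethylpentanoate
Conditions: HBr (gas), (PhCO2)2 (cat.), pentane, hν, 0 °C
Reagents that add atoms: hydrogen bromide, Br
Why: Radical-chain (anti-Markovnikov) hydrobromination puts bromine on the terminal carbon (C14) because the bromine atom adds to the unhindered CH2 end of the vinyl group; no stereocentre is formed.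

Step 2
Reactants: 2 methyl 5-bromo-3,3-dimethylpentanoate
Product: 3 5-bromo-3,3-dimethylpentanal
Conditions: i-Bu2AlH (1.05 equiv), CH2Cl2, −78 °C; aq. potassium sodium tartrate
Reagents that add atoms: none
Why: Partial ester reduction by an aluminium hydride at −78 °C stops at the aluminium hemiacetal, which releases the aldehyde on work-up, and the primary bromide is inert.

Step 3
Reactants: 3 5-bromo-3,3-dimethylpentanal; 4 dimethyl 2-bromopropanedioate
Product: 5 dimethyl 2-[(2S)-5-bromo-3,3-dimethyl-1-oxopentan-2-yl]propanedioate
Conditions: 3 (2 equiv), Ru(bpy)3Cl2 (0.5 mol %), (2R,5S)-2-tert-butyl-3,5-dimethylimidazolidin-4-one·CF3SO3H (20 mol %), 2,6-lutidine (2 equiv), DMF, blue LEDs, 23 °C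
Reagents that add atoms: none
Why: Photoredox organocatalytic α-alkylation of an aldehyde: the malonyl radical formed by single-electron reduction of 4 adds to the E-enamine on its Si face (the catalyst antipode is chosen so that this face is open), which sets C11 as S; the primary bromide is not reduced by the photocatalyst.

Step 4
Reactants: 5 dimethyl 2-[(2S)-5-bromo-3,3-dimethyl-1-oxopentan-2-yl]propanedioate
Product: 6 dimethyl (2R)-2-formyl-3,3-dimethylcyclopentane-1,1-dicarboxylate
Conditions: Cs2CO3 (1.2 equiv), DMF, 0 → 23 °C
Reagents that add atoms: none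
Why: Intramolecular malonate alkylation (5-exo-tet, helped by the gem-dimethyl group) closes the cyclopentane; carbonate deprotonates only the malonate C–H, so C11 keeps its configuration (the descriptor changes from S to R only through CIP priorities).

Step 5
Reactants: 7 acetone; 8 tetrabromomethane
Product: 9 1,1-dibromo-2-methylprop-1-ene
Conditions: PPh3 (4 equiv), CBr4 (2 equiv), CH2Cl2, 0 °C; then acetone, 0 → 40 °C
Reagents that add atoms: none
Why: Ramirez (Corey–Fuchs type) dibromoolefination of a ketone by the ylide Ph3P=CBr2.

Step 6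
Reactants: 9 1,1-dibromo-2-methylprop-1-ene; 10 (trimethylsilyl)methylmagnesium chloride
Product: 11 (2-bromo-3-methylbut-2-en-1-yl)trimethylsilane
Conditions: 10 (1.05 equiv, slow addition), Pd(PPh3)4 (3 mol %), THF, 0 → 23 °C
Reagents that add atoms: none
Why: Kumada coupling under zerovalent palladium catalysis; the first coupling gives a tetrasubstituted, more electron-rich vinyl bromide that undergoes oxidative addition more slowly, so one equivalent of Grignard reagent should stop at the mono-coupled allylsilane.

Step 7
Reactants: 6 dimethyl (2R)-2-formyl-3,3-dimethylcyclopentane-1,1-dicarboxylate; 11 (2-bromo-3-methylbut-2-en-1-yl)trimethylsilane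
Product: 13 methyl (3R,3aR,6aS)-4,4-dimethyl-3-[3-methyl-1-(trimethylsilyl)but-2-en-2-yl]-1-oxohexahydro-1H-cyclopenta[c]furan-6a-carboxylate, via hydroxy diester 12 (not isolated)
Conditions: 11, t-BuLi (2.0 equiv), Et2O, −78 °C; MgBr2·OEt2, −78 → −40 °C; then 6, CH2Cl2, −78 → 23 °C
Reagents that add atoms: none
Why: Bromine–lithium exchange, transmetalation and 1,2-addition of the alkenylmagnesium reagent to the aldehyde, then lactonisation of the alkoxide on the cis ester (this makes C3 a stereocentre and tells the two esters apart); magnesium chelated between the aldehyde oxygen and an ester carbonyl holds C=O over C3, so attack past H-11, away from the gem-dimethyl carbon C12, places the alkenyl group cis to H-11 on the convex face of the lactone.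

Step 8
Reactants: 13 methyl (3R,3aR,6aS)-4,4-dimethyl-3-[3-methyl-1-(trimethylsilyl)but-2-en-2-yl]-1-oxohexahydro-1H-cyclopenta[c]furan-6a-carboxylate
Product: 14 (3R,3aR,6aS)-4,4-dimethyl-3-[3-methyl-1-(trimethylsilyl)but-2-en-2-yl]-1-oxohexahydro-1H-cyclopenta[c]furan-6a-carboxylic acid
Conditions: NaSEt (3 equiv), DMF, 23 °C; then 0.5 M HCl, 0 °C
Reagents that add atoms: none
Why: SN2 dealkylation of a methyl ester by thiolate attacks the methyl carbon and not the hindered acyl carbon, so the lactone (whose C10–O carbon is secondary and shielded) and the allylsilane survive, and no stereocentre is touched.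

Step 9
Reactants: 15 1-phenylbutane-1,3-dione; 16 geranyl bromide
Product: 17 (6E)-7,11-dimethyl-1-phenyldodeca-6,10-diene-1,3-dione
Conditions: LiN(i-Pr)2 (2.1 equiv), THF, 0 °C; then 16, −78 → 0 °C
Reagents that add atoms: none
Why: γ-Alkylation of a β-diketone dianion: the less stabilised terminal carbanion is the more nucleophilic site and displaces the allylic bromide by SN2 with the E alkene unchanged.

Step 10
Reactants: 14 (3R,3aR,6aS)-4,4-dimethyl-3-[3-methyl-1-(trimethylsilyl)but-2-en-2-yl]-1-oxohexahydro-1H-cyclopenta[c]furan-6a-carboxylic acid; 17 (6E)-7,11-dimethyl-1-phenyldodeca-6,10-diene-1,3-dione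
Product: 19 (3R,3aR)-6a-(2-geranyl-3,5-dioxo-5-phenylpentanoyl)-4,4-dimethyl-3-[3-methyl-1-(trimethylsilyl)but-2-en-2-yl]hexahydro-1H-cyclopenta[c]furan-1-one (triketo lactone), via acid chloride 18 (not isolated)
Conditions: 14, Me2C=C(Cl)NMe2 (1.2 equiv), CH2Cl2, 0 → 23 °C; then added to the dilithio dianion of 17 (2.5 equiv; LiN(i-Pr)2, THF), −78 → −20 °C; cold aq. NH4Cl
Reagents that add atoms: none
Why: The acid chloride is made under neutral conditions (no HCl, so the allylsilane is safe) and acylates the terminal carbanion of the diketone dianion (the standard route to 1,3,5-triketones), the excess dianion deprotonating the product; the acid chloride outcompetes the lactone carbonyl, so C5 is joined to C4 and not to C2.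

Step 11
Reactants: 19 triketo lactone
Product: 21 dihydrofuran enol ether (C2–O–C10 ring fused to the 2-benzoyl trione ring at C2–C3; alkenyl on C10 cis to H-11), via hydroxy tetraketone 20 (not isolated)
Conditions: NaH (3.5 equiv), THF, 0 → 50 °C; AcOH quench; then pyridinium p-toluenesulfonate (10 mol %), 4 Å MS, PhMe, 50 °C
Reagents that add atoms: none
Why: Intramolecular Claisen (Dieckmann-type) C-acylation of the C1 diketonate by the lactone carbonyl, the closure used for acylphloroglucinols and 3-acyltetramic acids (Lacey–Dieckmann), is driven by the extra hydride that takes up the freed alkoxide; mild acid then adds the C10 hydroxyl to C2, the only ring carbonyl cis to it, and loss of water gives the vinylogous ester with retention at C10.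

Step 12
Reactants: 21 dihydrofuran enol ether
Product: 22 bicyclo[4.3.1]decane trione with the C1–C8 bond and a C10=C7 allylsilane (seven-membered ring C1–C8–C7=C10–C11–C3–C2)
Conditions: i-Pr2NEt (1.5 equiv), PhMe (0.01 M), 110 °C, sealed tube, Ar; dilute citric acid wash
Reagents that add atoms: none
Why: Heating brings the allyl vinyl ether C1=C2–O–C10–C7=C8 into a chair-like six-atom array held by the two-atom tether C3–C11 (a bicyclo[3.2.1]octane-like transition state), and a concerted [3,3] shift forms C1–C8 while O–C10 breaks and C2=O and C10=C7 appear. The closest known reactions are the Claisen rearrangement of O-allyl enol ethers of 2-acyl-1,3-diones and the ring-expanding Claisen rearrangement of 2-alkylidene-5-vinyltetrahydrofurans to cyclohept-4-enones. The seven-membered carbocycle is closed by a two-atom ring expansion of the five-membered ether (C1, C8 and C7 enter the ring, oxygen leaves it), not by end-to-end cyclisation, and the tether enforces the cis C10=C7 alkene. The one new stereocentre, C1, is controlled by C3 and C11 through C10: C8 can reach C1 only on the face where the C10–C7 bond lies, and with the alkenyl group on the convex face (cis to H-11) this is the face that gives the out,out-bridged skeleton of the target. The step needs the pericyclic path to win over heterolysis of the allylic C10–O bond (1,3-shift or diene formation); the large driving force from vinylogous ester to C-alkylated 2-acyl-1,3-dione, the non-polar solvent and the amine, which holds the acidic C5 enol as its enolate so that no proton assists ionisation, favour the concerted shift. The silylmethyl group on C7 is a spectator that marks C6 for the next step.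

Step 13
Reactants: 22 bicyclo[4.3.1]decane trione allylsilane
Product: 23 bicyclo[4.3.1]decane trione with C10H2 and an exocyclic C7=C6H2 methylene
Conditions: CF3CO2H (5 equiv), CH2Cl2, −20 → 0 °C; aq. NaHCO3
Reagents that add atoms: none
Why: Protodesilylation of an allylsilane (SE2′): the proton adds to C10, γ to silicon, through the β-silyl cation at C7, and loss of silicon leaves the exocyclic methylene; at low temperature the allylsilane should be protonated far faster than the geranyl alkenes.

Step 14
Reactants: 23 exocyclic methylene trione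
Product: 24 CNP0168637.1
Conditions: Mn(OAc)3·2H2O (2.2 equiv), degassed EtOH, 23 → 60 °C
Reagents that add atoms: none
Why: Oxidative free-radical cyclisation with Mn(OAc)3: the trivalent manganese enolate of the C4/C9 diketone gives the C5 radical, which adds to the unsubstituted terminus C6 of the 1,1-disubstituted alkene (endo closure, the usual mode for such alkenes) to give the bridgehead radical at C7, and this takes hydrogen from ethanol; the cage allows only the outward C7–H and fixes C5.

**Compound list**

1 | methyl 3,3-dimethylpent-4-enoate | C=CC(C)(C)CC(=O)OC | starting material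
2 | methyl 5-bromo-3,3-dimethylpentanoate | BrCCC(C)(C)CC(=O)OC | intermediate
3 | 5-bromo-3,3-dimethylpentanal | BrCCC(C)(C)CC=O | intermediate
4 | dimethyl 2-bromopropanedioate | COC(=O)C(Br)C(=O)OC | starting material
5 | dimethyl 2-[(2S)-5-bromo-3,3-dimethyl-1-oxopentan-2-yl]propanedioate | O=C[C@@H](C(C(=O)OC)C(=O)OC)C(C)(C)CCBr | intermediate
6 | dimethyl (2R)-2-formyl-3,3-dimethylcyclopentane-1,1-dicarboxylate | O=C[C@@H]1C(C)(C)CCC1(C(=O)OC)C(=O)OC | intermediate
7 | acetone | CC(C)=O | starting material
8 | tetrabromomethane | BrC(Br)(Br)Br | starting material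
9 | 1,1-dibromo-2-methylprop-1-ene | CC(C)=C(Br)Br | intermediate
10 | (trimethylsilyl)methylmagnesium chloride | C[Si](C)(C)C[Mg]Cl | starting material
11 | (2-bromo-3-methylbut-2-en-1-yl)trimethylsilane | CC(C)=C(Br)C[Si](C)(C)C | intermediate
12 | dimethyl (2R)-2-[(1R)-1-hydroxy-3-methyl-2-[(trimethylsilyl)methyl]but-2-en-1-yl]-3,3-dimethylcyclopentane-1,1-dicarboxylate (hydroxy diester) | COC(=O)C1(C(=O)OC)CCC(C)(C)[C@H]1[C@@H](O)C(C[Si](C)(C)C)=C(C)C | intermediate
13 | methyl (3R,3aR,6aS)-4,4-dimethyl-3-[3-methyl-1-(trimethylsilyl)but-2-en-2-yl]-1-oxohexahydro-1H-cyclopenta[c]furan-6a-carboxylate (ring C3 = C10, C3a = C11, C6a = C3 of the target; cis-fused, alkenyl cis to H-3a) | COC(=O)[C@]12CCC(C)(C)[C@H]1[C@H](C(C[Si](C)(C)C)=C(C)C)OC2=O | intermediate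
14 | (3R,3aR,6aS)-4,4-dimethyl-3-[3-methyl-1-(trimethylsilyl)but-2-en-2-yl]-1-oxohexahydro-1H-cyclopenta[c]furan-6a-carboxylic acid | OC(=O)[C@]12CCC(C)(C)[C@H]1[C@H](C(C[Si](C)(C)C)=C(C)C)OC2=O | intermediate
15 | 1-phenylbutane-1,3-dione | CC(=O)CC(=O)c1ccccc1 | starting material
16 | geranyl bromide, (2E)-1-bromo-3,7-dimethylocta-2,6-diene | CC(C)=CCC/C(C)=C/CBr | starting material
17 | (6E)-7,11-dimethyl-1-phenyldodeca-6,10-diene-1,3-dione | CC(C)=CCC/C(C)=C/CCC(=O)CC(=O)c1ccccc1 | intermediate
18 | acid chloride of 14 (6a-carbonyl chloride, ring stereocentres unchanged) | O=C(Cl)[C@]12CCC(C)(C)[C@H]1[C@H](C(C[Si](C)(C)C)=C(C)C)OC2=O | intermediate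
19 | triketo lactone: lactone of 14 whose C4 carbonyl carries CH(geranyl)–CO–CH2–COPh (C5 epimers and enol forms) | CC(C)=CCC/C(C)=C/CC(C(=O)CC(=O)c1ccccc1)C(=O)[C@]12CCC(C)(C)[C@H]1[C@H](C(C[Si](C)(C)C)=C(C)C)OC2=O | intermediate
20 | hydroxy tetraketone: 7-benzoyl-9-geranyl-2,2-dimethyl-1-[1-hydroxy-3-methyl-2-[(trimethylsilyl)methyl]but-2-en-1-yl]spiro[4.5]decane-6,8,10-trione, C6 carbonyl (target C2) cis to the carbinol side chain, C11 and C10 as in 12 | CC(C)=CCC/C(C)=C/CC1C(=O)[C@@]2(CCC(C)(C)[C@H]2[C@@H](O)C(C[Si](C)(C)C)=C(C)C)C(=O)C(C(=O)c2ccccc2)C1=O | intermediate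
21 | dihydrofuran enol ether: O on C2 bonded to C10, enol ether double bond C1=C2 with benzoyl on C1, ketones at C4 and C9, geranyl on C5, cyclopentane cis-fused at C3–C11, alkenyl on C10 cis to H-11 | CC(C)=CCC/C(C)=C/CC1C(=O)[C@]23CCC(C)(C)[C@H]2[C@H](C(C[Si](C)(C)C)=C(C)C)OC3=C(C(=O)c2ccccc2)C1=O | intermediate
22 | bicyclo[4.3.1]decane-2,4,9-trione (target locants): C1 (benzoyl) bonded to C8, seven-membered ring C1–C8–C7=C10–C11–C3–C2 with CH2SiMe3 on C7, geranyl on C5 | CC(C)=CCC/C(C)=C/CC1C(=O)[C@]23CCC(C)(C)[C@H]2C=C(C[Si](C)(C)C)C(C)(C)[C@](C(=O)c2ccccc2)(C1=O)C3=O | intermediate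
23 | as 22 with C10H2 and an exocyclic C7=C6H2 methylene in place of the allylsilane | CC(C)=CCC/C(C)=C/CC1C(=O)[C@]23CCC(C)(C)[C@H]2CC(=C)C(C)(C)[C@](C(=O)c2ccccc2)(C1=O)C3=O | intermediate
24 | CNP0168637.1 | CC(C)=CCC/C(C)=C/C[C@@]12C[C@H]3C[C@@H]4C(C)(C)CC[C@]4(C1=O)C(=O)[C@@](C(=O)c1ccccc1)(C2=O)C3(C)C | target

**Step count**

Total: 14 steps. Longest linear sequence: 11 steps (steps 1–4, 7, 8, 10–14).

**Steps most likely to fail**

Step 12. Heterolysis of the allylic C10–O bond may outrun the concerted shift, with the ion pair collapsing at C10 (a 1,3-shift) or losing a proton to a diene; the congested C1–C8 bond raises the temperature at which this competition is decided. The fallback sets out from 21 and returns at 22. It removes the acidic enol that assists ionisation: TMSCHN2 (MeOH–PhMe, 0 °C) converts 21 into the C4 methyl enol ether F1, a neutral 3,5-dialkoxy-cyclohexa-2,5-dienone (the C9 regioisomer would converge). Thermolysis in PhMe (110–140 °C) should then give the rearranged methyl ether F2 by the same shift. LiCl in DMSO at 120 °C cleaves the vinylogous methyl ester by SN2 at the methyl group and gives 22.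

Step 14. The C5 radical may close in the exo sense on C7, or the bridgehead radical may be oxidised by trivalent manganese and captured by acetate before hydrogen transfer. The fallback sets out from 23 and returns at 24. It generates the radical reductively: NBS (CH2Cl2, 0 °C) brominates the enolised C5 to give the C5 bromide F3. Bu3SnH added slowly with AIBN in benzene at 80 °C gives the same C5 radical; the low stannane concentration lets a reversible exo adduct drain into the tertiary C7 radical, which the stannane reduces to 24.

Step 11. The stabilised C1 diketonate may add too slowly to the hindered lactone carbonyl, or the hydroxy tetraketone may revert by retro-Claisen relactonisation before it is dehydrated. The fallback sets out from 13 and returns at 22; it closes the ring through C5–C4 with an ordinary ketone enolate. The kinetic lithium enolate of commercial (E)-geranylacetone (LiN(i-Pr)2, THF, −78 °C) adds to the lactone carbonyl of 13, and pyridinium p-toluenesulfonate dehydrates the hemiketal to the acylmethylene tetrahydrofuran F4. LiN(SiMe3)2 closes C5 onto the C4 methyl ester (Dieckmann) to give the enol ether dione lacking benzoyl F5. TMSCHN2 gives its C4 methyl enol ether F6, whose only acidic hydrogen is the vinylic C1–H. Lithium 2,2,6,6-tetramethylpiperidide followed by benzoyl chloride (the usual late C-acylation of such vinylogous esters) gives F1, which continues through F2 to 22 as in the first fallback.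

Further compounds
F1 | step 12 | C4 methyl enol ether of 21 | CC(C)=CCC/C(C)=C/CC1=C(OC)[C@]23CCC(C)(C)[C@H]2[C@H](C(C[Si](C)(C)C)=C(C)C)OC3=C(C(=O)c2ccccc2)C1=O
F2 | step 12 | C4 methyl enol ether of 22 | CC(C)=CCC/C(C)=C/CC1=C(OC)[C@]23CCC(C)(C)[C@H]2C=C(C[Si](C)(C)C)C(C)(C)[C@](C(=O)c2ccccc2)(C1=O)C3=O
F3 | step 14 | C5 bromide of 23 | CC(C)=CCC/C(C)=C/CC1(Br)C(=O)[C@]23CCC(C)(C)[C@H]2CC(=C)C(C)(C)[C@](C(=O)c2ccccc2)(C1=O)C3=O
F4 | step 11 | acylmethylene tetrahydrofuran from 13 and geranylacetone (C1=C2 enol ether, C4 methyl ester retained) | COC(=O)[C@]12CCC(C)(C)[C@H]1[C@H](C(C[Si](C)(C)C)=C(C)C)O/C2=C/C(=O)CC/C=C(\C)CCC=C(C)C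
F5 | step 11 | enol ether dione lacking benzoyl (21 with H on C1) | CC(C)=CCC/C(C)=C/CC1C(=O)[C@]23CCC(C)(C)[C@H]2[C@H](C(C[Si](C)(C)C)=C(C)C)OC3=CC1=O
F6 | step 11 | C4 methyl enol ether of F5 | CC(C)=CCC/C(C)=C/CC1=C(OC)[C@]23CCC(C)(C)[C@H]2[C@H](C(C[Si](C)(C)C)=C(C)C)OC3=CC1=O
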